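**Assumption:** the target is taken as the open keto-phenol form drawn, with (3S,4S) at the lactone and (S) at the side-chain carbon (my CIP assignment from the SMILES); 3-(bromomethyl)cyclobutan-1-one is taken as a purchasable building block.

## Retrosynthetic overview

1. Target 23 ⇐ tris-silyl ether 22 (fluoride); the side-chain CH(CH2OH) centre ⇐ catalyst-controlled hydroxymethylation of deoxybenzoin 20 with formaldehyde.
2. 20 ⇐ Pd α-arylation of acetophenone 19 with lactone aryl bromide 15 (ring B–Cα bond).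
3. 15 ⇐ trans-selective enolate alkylation of (S)-β-benzyl lactone 8 with benzyl bromide 13 (ring B from p-cresol).
4. 8 ⇐ desymmetrising asymmetric Baeyer–Villiger ring expansion of cyclobutanone 6 ⇐ Ni cross-electrophile coupling of aryl bromide 4 with 3-(bromomethyl)cyclobutanone.
5. 4 and 19 ⇐ catechol. Ring order: the γ-lactone is the only ring made (four-membered ketone → five-membered lactone by 1,2-shift); the three arenes are bought.

## Route

Step 1
Reactants: 1 catechol
Product: 2 guaiacol (2-methoxyphenol)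
Conditions: MeI (1.0 equiv), K2CO3 (1.0 equiv), catechol (2 equiv), acetone, reflux
Reagents that add atoms: iodomethane, CI
Why: Williamson mono-O-methylation; excess catechol keeps the diether low and is washed out with water.

Step 2
Reactants: 2 guaiacol
Product: 3 4-bromo-2-methoxyphenol
Conditions: NBS (1.0 equiv), MeCN, 0 °C
Reagents that add atoms: N-bromosuccinimide, O=C1CCC(=O)N1Br
Why: Electrophilic aromatic bromination goes para to the free OH, the strongest director.

Step 3
Reactants: 3 4-bromo-2-methoxyphenol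
Product: 4 (4-bromo-2-methoxyphenoxy)tri(propan-2-yl)silane
Conditions: TIPSCl, imidazole, DMF, rt
Reagents that add atoms: chlorotri(propan-2-yl)silane, CC(C)[Si](Cl)(C(C)C)C(C)C
Why: Phenol silylation; TIPS survives organolithium, enolate, phosphate base and aqueous Lewis acid and comes off with fluoride at the end.

Step 4
Reactants: 4 (4-bromo-2-methoxyphenoxy)tri(propan-2-yl)silane; 5 3-(bromomethyl)cyclobutan-1-one
Product: 6 3-{[3-methoxy-4-(triisopropylsilyloxy)phenyl]methyl}cyclobutan-1-one
Conditions: NiI2 hydrate (10 mol %), 4,4′-dimethoxy-2,2′-bipyridine (10 mol %), NaI (25 mol %), pyridine (10 mol %), Zn dust (2 equiv), DMPU, 60 °C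
Reagents that add atoms: none
Why: Ni-catalysed reductive cross-electrophile coupling of an aryl bromide with a primary alkyl bromide tolerates the ketone and gives the prochiral 3-benzylcyclobutanone directly.

Step 5
Reactants: 6 3-{[3-methoxy-4-(triisopropylsilyloxy)phenyl]methyl}cyclobutan-1-one
Product: 8 (4S)-4-{[3-methoxy-4-(triisopropylsilyloxy)phenyl]methyl}oxolan-2-one, via Criegee peroxyhemiketal 7 (not isolated)
Conditions: Sc(OTf)3 (5 mol %), chiral N,N′-dioxide ligand (6 mol %, antipode giving 4S), m-CPBA (1.2 equiv), Al(Oi-Pr)3 (0.5 equiv), EtOAc, −20 °C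
Reagents that add atoms: m-CPBA, OOC(=O)c1cccc(Cl)c1
Why: Catalytic asymmetric Baeyer–Villiger ring expansion; in the Sc-bound Criegee adduct only one of the two enantiotopic α-CH2 groups is antiperiplanar to the O–O bond and shifts to oxygen, which sets C4 as S (any R-series material becomes a separable diastereomer after step 13).

Step 6
Reactants: 9 p-cresol
Product: 10 2,6-dibromo-4-methylphenol
Conditions: Br2 (2.05 equiv), AcOH, 0 °C to rt
Reagents that add atoms: bromine, BrBr
Why: Electrophilic aromatic bromination at both positions ortho to OH, the para position being blocked.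

Step 7
Reactants: 10 2,6-dibromo-4-methylphenol
Product: 11 2-bromo-6-methoxy-4-methylphenol
Conditions: NaOMe (2.2 equiv), CuI (10 mol %), DMF/MeOH, 100 °C, stopped at mono-substitution; dilute acid work-up
Reagents that add atoms: sodium methoxide, [Na+].[O-]C
Why: Ullmann-type Cu-catalysed methoxylation; the mono-methoxy phenoxide is more electron-rich and reacts more slowly, so the reaction can be held at one exchange.

Step 8
Reactants: 11 2-bromo-6-methoxy-4-methylphenol
Product: 12 (2-bromo-6-methoxy-4-methylphenoxy)(tert-butyl)dimethylsilane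
Conditions: TBSCl, imidazole, DMF, 40 °C
Reagents that add atoms: tert-butyl(chloro)dimethylsilane, CC(C)(C)[Si](C)(C)Cl
Why: Silylation of the hindered phenol; TBS is small enough beside the bromide for the later Pd step and is inert to radical bromination.

Step 9
Reactants: 12 (2-bromo-6-methoxy-4-methylphenoxy)(tert-butyl)dimethylsilane
Product: 13 [2-bromo-4-(bromomethyl)-6-methoxyphenoxy](tert-butyl)dimethylsilane
Conditions: NBS (1.05 equiv), AIBN (5 mol %), PhCF3, 85 °C
Reagents that add atoms: N-bromosuccinimide, O=C1CCC(=O)N1Br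
Why: Wohl–Ziegler benzylic bromination of the only methyl group under radical conditions in a non-polar solvent.

Step 10
Reactants: 8 (4S)-4-{[3-methoxy-4-(triisopropylsilyloxy)phenyl]methyl}oxolan-2-one; 13 [2-bromo-4-(bromomethyl)-6-methoxyphenoxy](tert-butyl)dimethylsilane
Product: 15 (3S,4S)-3-{[3-bromo-4-(tert-butyldimethylsilyloxy)-5-methoxyphenyl]methyl}-4-{[3-methoxy-4-(triisopropylsilyloxy)phenyl]methyl}oxolan-2-one, via lithium enolate 14 (not isolated)
Conditions: LiHMDS (1.1 equiv), THF, −78 °C; then 13, DMPU, −78 to −40 °C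
Reagents that add atoms: none
Why: Lactone enolate alkylation; the benzyl bromide adds anti to the C4 benzyl group, which sets C3 as S (trans, substrate control).

Step 11
Reactants: 4 (4-bromo-2-methoxyphenoxy)tri(propan-2-yl)silane; 16 N-methoxy-N-methylacetamide
Product: 19 1-[3-methoxy-4-(triisopropylsilyloxy)phenyl]ethan-1-one, via aryllithium 17 (not isolated), via tetrahedral lithium adduct 18 (not isolated)
Conditions: n-BuLi (1.05 equiv), THF, −78 °C; then 16; then H2O
Reagents that add atoms: none
Why: Br/Li exchange followed by Weinreb amide acylation, which stops at the ketone because the chelated adduct is stable until work-up.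

Step 12
Reactants: 15 (3S,4S)-3-{[3-bromo-4-(tert-butyldimethylsilyloxy)-5-methoxyphenyl]methyl}-4-{[3-methoxy-4-(triisopropylsilyloxy)phenyl]methyl}oxolan-2-one; 19 1-[3-methoxy-4-(triisopropylsilyloxy)phenyl]ethan-1-one
Product: 20 (3S,4S)-3-{[4-(tert-butyldimethylsilyloxy)-3-methoxy-5-{2-[3-methoxy-4-(triisopropylsilyloxy)phenyl]-2-oxoethyl}phenyl]methyl}-4-{[3-methoxy-4-(triisopropylsilyloxy)phenyl]methyl}oxolan-2-one
Conditions: Pd2(dba)3 (2.5 mol %), Xantphos (6 mol %), K3PO4 (2.3 equiv), 19 (1.5 equiv), toluene, 90 °C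
Reagents that add atoms: none
Why: Pd-catalysed ketone α-arylation with a weak base that spares the lactone (epimerisation at C3 would only return the favoured trans isomer), and the ortho-silyloxy group blocks a second arylation.

Step 13
Reactants: 20 (3S,4S)-3-{[4-(tert-butyldimethylsilyloxy)-3-methoxy-5-{2-[3-methoxy-4-(triisopropylsilyloxy)phenyl]-2-oxoethyl}phenyl]methyl}-4-{[3-methoxy-4-(triisopropylsilyloxy)phenyl]methyl}oxolan-2-one; 21 formaldehyde
Product: 22 (3S,4S)-3-{[4-(tert-butyldimethylsilyloxy)-3-[(2S)-3-hydroxy-1-[3-methoxy-4-(triisopropylsilyloxy)phenyl]-1-oxopropan-2-yl]-5-methoxyphenyl]methyl}-4-{[3-methoxy-4-(triisopropylsilyloxy)phenyl]methyl}oxolan-2-one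
Conditions: Sc(OTf)3 (10 mol %), chiral N,N′-dioxide ligand (11 mol %, antipode giving 2S), 2,6-lutidine (20 mol %), 37% aq. HCHO (3 equiv), THF, −20 °C
Reagents that add atoms: none
Why: Proposed new method: a direct, catalyst-controlled aldol of an acyclic aryl benzyl ketone with formaldehyde, in which Sc(III) in the chiral N,N′-dioxide pocket binds the carbonyl of 20 and acidifies the doubly benzylic CH2 (pKa about 18, like the 3-aryl oxindoles that already undergo this reaction) so that lutidine gives the (Z)-Sc enolate, the ligand shields one face and the open face adds HCHO to form the C–CH2OH bond and the (S) centre (the ligand antipode is picked by screening, the lactone centres give no bias and the minor epimer is a separable diastereomer), while the product's tertiary C–H beside the twisted ortho-silyloxy aryl re-enolises far more slowly and keeps its configuration; the closest known reaction types are the Sc–N,N′-dioxide hydroxymethylation of oxindoles with formalin and the Sc–bipyridine hydroxymethylation of preformed silyl enol ethers.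

Step 14
Reactants: 22 (3S,4S)-3-{[4-(tert-butyldimethylsilyloxy)-3-[(2S)-3-hydroxy-1-[3-methoxy-4-(triisopropylsilyloxy)phenyl]-1-oxopropan-2-yl]-5-methoxyphenyl]methyl}-4-{[3-methoxy-4-(triisopropylsilyloxy)phenyl]methyl}oxolan-2-one
Product: 23 (3S,4S)-3-{[4-hydroxy-3-[(2S)-3-hydroxy-1-(4-hydroxy-3-methoxyphenyl)-1-oxopropan-2-yl]-5-methoxyphenyl]methyl}-4-[(4-hydroxy-3-methoxyphenyl)methyl]oxolan-2-one
Conditions: TBAF (3.5 equiv), AcOH (3.5 equiv), THF, 0 °C; pH 6 buffer work-up
Reagents that add atoms: none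
Why: Acetic acid-buffered fluoride desilylation of the three aryl silyl ethers stays near neutral, which avoids retro-aldol or epimerisation at the α-aryl ketone and acid-induced cyclodehydration to a benzofuran.

## Compound list

1 | catechol (benzene-1,2-diol) | Oc1ccccc1O | starting material
2 | guaiacol (2-methoxyphenol) | COc1ccccc1O | intermediate
3 | 4-bromo-2-methoxyphenol | COc1cc(Br)ccc1O | intermediate
4 | (4-bromo-2-methoxyphenoxy)tri(propan-2-yl)silane | COc1cc(Br)ccc1O[Si](C(C)C)(C(C)C)C(C)C | intermediate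
5 | 3-(bromomethyl)cyclobutan-1-one | O=C1CC(CBr)C1 | starting material
6 | 3-{[3-methoxy-4-(triisopropylsilyloxy)phenyl]methyl}cyclobutan-1-one | COc1cc(CC2CC(=O)C2)ccc1O[Si](C(C)C)(C(C)C)C(C)C | intermediate
7 | Criegee peroxyhemiketal: 1-hydroxy-3-{[3-methoxy-4-(triisopropylsilyloxy)phenyl]methyl}cyclobutyl 3-chlorobenzenecarboperoxoate | COc1cc(CC2CC(O)(OOC(=O)c3cccc(Cl)c3)C2)ccc1O[Si](C(C)C)(C(C)C)C(C)C | intermediate
8 | (4S)-4-{[3-methoxy-4-(triisopropylsilyloxy)phenyl]methyl}oxolan-2-one | COc1cc(C[C@@H]2COC(=O)C2)ccc1O[Si](C(C)C)(C(C)C)C(C)C | intermediate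
9 | p-cresol (4-methylphenol) | Cc1ccc(O)cc1 | starting material
10 | 2,6-dibromo-4-methylphenol | Cc1cc(Br)c(O)c(Br)c1 | intermediate
11 | 2-bromo-6-methoxy-4-methylphenol | COc1cc(C)cc(Br)c1O | intermediate
12 | (2-bromo-6-methoxy-4-methylphenoxy)(tert-butyl)dimethylsilane | COc1cc(C)cc(Br)c1O[Si](C)(C)C(C)(C)C | intermediate
13 | [2-bromo-4-(bromomethyl)-6-methoxyphenoxy](tert-butyl)dimethylsilane | COc1cc(CBr)cc(Br)c1O[Si](C)(C)C(C)(C)C | intermediate
14 | lithium enolate of 8 (4S) | COc1cc(C[C@@H]2COC(O[Li])=C2)ccc1O[Si](C(C)C)(C(C)C)C(C)C | intermediate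
15 | (3S,4S)-3-{[3-bromo-4-(tert-butyldimethylsilyloxy)-5-methoxyphenyl]methyl}-4-{[3-methoxy-4-(triisopropylsilyloxy)phenyl]methyl}oxolan-2-one | COc1cc(C[C@@H]2COC(=O)[C@H]2Cc2cc(OC)c(O[Si](C)(C)C(C)(C)C)c(Br)c2)ccc1O[Si](C(C)C)(C(C)C)C(C)C | intermediate
16 | N-methoxy-N-methylacetamide | CC(=O)N(C)OC | starting material
17 | [3-methoxy-4-(triisopropylsilyloxy)phenyl]lithium | COc1cc([Li])ccc1O[Si](C(C)C)(C(C)C)C(C)C | intermediate
18 | lithium 1-[methoxy(methyl)amino]-1-[3-methoxy-4-(triisopropylsilyloxy)phenyl]ethan-1-olate | COc1cc(C(C)(O[Li])N(C)OC)ccc1O[Si](C(C)C)(C(C)C)C(C)C | intermediate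
19 | 1-[3-methoxy-4-(triisopropylsilyloxy)phenyl]ethan-1-one | COc1cc(C(C)=O)ccc1O[Si](C(C)C)(C(C)C)C(C)C | intermediate
20 | (3S,4S)-3-{[4-(tert-butyldimethylsilyloxy)-3-methoxy-5-{2-[3-methoxy-4-(triisopropylsilyloxy)phenyl]-2-oxoethyl}phenyl]methyl}-4-{[3-methoxy-4-(triisopropylsilyloxy)phenyl]methyl}oxolan-2-one | COc1cc(C[C@@H]2COC(=O)[C@H]2Cc2cc(OC)c(O[Si](C)(C)C(C)(C)C)c(CC(=O)c3ccc(O[Si](C(C)C)(C(C)C)C(C)C)c(OC)c3)c2)ccc1O[Si](C(C)C)(C(C)C)C(C)C | intermediate
21 | formaldehyde (37% aqueous) | C=O | starting material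
22 | (3S,4S)-3-{[4-(tert-butyldimethylsilyloxy)-3-[(2S)-3-hydroxy-1-[3-methoxy-4-(triisopropylsilyloxy)phenyl]-1-oxopropan-2-yl]-5-methoxyphenyl]methyl}-4-{[3-methoxy-4-(triisopropylsilyloxy)phenyl]methyl}oxolan-2-one | COc1cc(C[C@@H]2COC(=O)[C@H]2Cc2cc(OC)c(O[Si](C)(C)C(C)(C)C)c([C@@H](CO)C(=O)c3ccc(O[Si](C(C)C)(C(C)C)C(C)C)c(OC)c3)c2)ccc1O[Si](C(C)C)(C(C)C)C(C)C | intermediate
23 | (3S,4S)-3-{[4-hydroxy-3-[(2S)-3-hydroxy-1-(4-hydroxy-3-methoxyphenyl)-1-oxopropan-2-yl]-5-methoxyphenyl]methyl}-4-[(4-hydroxy-3-methoxyphenyl)methyl]oxolan-2-one (CNP0281222.1) | COc1cc(C[C@@H]2COC(=O)[C@H]2Cc2cc(OC)c(O)c([C@@H](CO)C(=O)c3ccc(O)c(OC)c3)c2)ccc1O | target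

## Step count and risks

Total steps: 14. Longest linear sequence: 9 (steps 1, 2, 3, 4, 5, 10, 12, 13, 14).

The three steps most likely to fail:

**Step 13 (the proposed new reaction).** The risks are low conversion of a monodentate ketone, a second hydroxymethylation or dehydration to the enone, and erosion of the new centre. The fallback uses known chemistry and sets out from 20. Soft enolisation with TMSOTf and Et3N in CH2Cl2 at 0 °C gives the (Z)-trimethylsilyl enol ether of 20 F4. A Mukaiyama-type hydroxymethylation of this isolated silicon enolate with aqueous formaldehyde, catalysed by Sc(OTf)3 and a chiral 2,2′-bipyridine diol ligand in DME/water at −20 °C, then returns to the route at 22.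

**Step 12.** The risks are slow oxidative addition beside the silyloxy group, attack of the ketone enolate on the lactone, and loss of a silyl group to the basic enolate. The fallback removes the base altogether and sets out from 19. TMSOTf and Et3N give trimethyl({1-[3-methoxy-4-(triisopropylsilyloxy)phenyl]ethenyl}oxy)silane F3. Pd-catalysed coupling of F3 with 15 in the presence of Bu3SnF (tin enolate formed in the flask; Pd(OAc)2, P(t-Bu)3, toluene, 100 °C) returns to the route at 20.

**Step 7.** The risk is a statistical mixture of starting dibromide, mono- and di-methoxy products. The fallback installs the two ortho groups one after the other and sets out from 9. One equivalent of Br2 in CH2Cl2 at 0 °C gives 2-bromo-4-methylphenol F1. Cu-catalysed methoxylation with NaOMe in DMF, driven to full conversion, gives 2-methoxy-4-methylphenol F2. Bromination ortho to the hydroxyl with Br2 in AcOH/NaOAc then returns to the route at 11.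

Further compounds
F1 | step 7 | 2-bromo-4-methylphenol | Cc1ccc(O)c(Br)c1
F2 | step 7 | 2-methoxy-4-methylphenol | COc1cc(C)ccc1O
F3 | step 12 | trimethyl({1-[3-methoxy-4-(triisopropylsilyloxy)phenyl]ethenyl}oxy)silane | C=C(O[Si](C)(C)C)c1ccc(O[Si](C(C)C)(C(C)C)C(C)C)c(OC)c1
F4 | step 13 | (Z)-trimethylsilyl enol ether of 20 | COc1cc(C[C@@H]2COC(=O)[C@H]2Cc2cc(OC)c(O[Si](C)(C)C(C)(C)C)c(/C=C(\O[Si](C)(C)C)c3ccc(O[Si](C(C)C)(C(C)C)C(C)C)c(OC)c3)c2)ccc1O[Si](C(C)C)(C(C)C)C(C)C
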